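## The problem

The target 9 is the hexacosyl ester of 3-(4-hydroxyphenyl)propanoic acid. It has a para-disubstituted benzene ring (ring A) with a free hydroxyl at C4' and, at C1', a three-carbon chain C3–C2–C1 whose carboxyl carbon C1 is esterified with an unbranched C26 alcohol. There is no stereocentre and no ring to construct other than ring A, which can be bought, so the difficulties are chemoselectivity and handling. The phenol is both a nucleophile and an acidic site: it would be acylated by any activated ester and would quench basic or organometallic intermediates, so it has to be masked while the carbon–carbon bond is made. The primary alkyl ester at C1 must survive every later operation, which excludes aqueous hydroxide, hydride reagents and unbuffered alkoxide or fluoride, and the final unmasking must leave it alone. The C26 chain governs the physical behaviour: every intermediate that carries it is a wax with poor solubility in polar media and little chromatographic contrast, so by-products bearing the same chain must be kept few. The enabling feature is the bond between C1' of ring A and the benzylic carbon C3. Seen from C3, the unit CH2CH2CO2R is a succinic acid monoester that has lost one carboxyl group, so a redox-active ester of a succinate half-ester can deliver C3 as a radical to an aryl halide.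

## Retrosynthesis

**9 ⇒ 8 (O–Si bond).** The phenol of 9 is traced back to the tert-butyldimethylsilyl ether 8. A silyl ether is preferred to an ester-type mask because its removal by buffered fluoride is orthogonal to the C1 ester. It is preferred to leaving the phenol free because the coupling partner 5 is an acylating agent. The forward step must cleave O–Si without generating a free phenoxide that could attack the ester.

**8 ⇒ 5 + 7 (C1'–C3 bond).** The aryl–alkyl bond is cut to give the N-hydroxyphthalimide ester 5 and the aryl iodide 7. Three neighbouring cuts were weighed:
- The acyl C1–O bond would lead to a preformed arylpropanoic acid and the alcohol 2. It is the shortest path on paper, but it forms no skeletal bond and leaves the arylpropanoate unit to be purchased rather than made.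
- Cutting the same C1'–C3 bond at the alkene oxidation level (aryl halide plus acrylate) needs a later reduction.
- The C2–C3 cut (benzylic halide plus ester enolate) needs strong base beside a wax ester and risks double alkylation.

The chosen cut joins two electrophiles directly at the correct oxidation level and is convergent. The precursors are much simpler: 7 is a protected commodity phenol and 5 is a C4 diacid derivative. The forward reaction must give cross-coupling rather than dimerisation of either partner.

**5 ⇒ 3 + 4 (acyl C–O–N bond).** The redox-active ester is disconnected to the half-acid 3 and N-hydroxyphthalimide 4. The forward reaction is a carbodiimide condensation that must leave the hexacosyl ester at the other end of 3 untouched, which it should, since only the free carboxyl is activated.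

**3 ⇒ 1 + 2 (ester C–O bond).** The half-ester 3 comes from succinic anhydride 1 and 1-hexacosanol 2. Opening the cyclic anhydride is preferred to mono-esterification of the diacid because it cannot proceed to the diester, so no statistical mixture of wax esters arises. The cheap partner 1 can be used in excess to consume the valuable alcohol.

**7 ⇒ 6 (O–Si bond).** The aryl iodide 7 is the silyl ether of 4-iodophenol 6. The iodine already sits para to oxygen, so the regiochemistry of the target is bought and not made.

## Roads not taken

**Alternative 1:** The cut passes through ring A itself. Hexacosyl 5-oxopentanoate A1 and but-3-en-2-one A2 would be combined under pyrrolidine catalysis and then acid: Michael addition forms one ring bond and aldol condensation the second, closing a six-membered carbocycle. The product is the 4-substituted cyclohexenone A3, hexacosyl 3-(4-oxocyclohex-2-en-1-yl)propanoate, a racemate whose single stereocentre vanishes when the ring is dehydrogenated to the phenol 9.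
- Merits: the para relationship is built into the annulation, and no halogen and no phenol protecting group are needed. In protecting-group count this road is better than the chosen one.
- Weak points: it constructs a benzene ring that is available at negligible cost. A1 requires an aldehyde and an ester at different oxidation levels on a wax chain, so several steps are needed to reach it. The enolisable aldehyde can self-condense and A2 can polymerise. The final dehydrogenation of A3 is an oxidation at elevated temperature on a wax ester that may stop short or over-oxidise.
- Comparison: the chosen plan sets against the protecting-group advantage a shorter sequence, an aromatic ring taken from the shelf, and no redox adjustment at any stage.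

**Alternative 2:** The C2–C3 bond and the C1–O bond are cut together. The diazoketone A4, 1-[4-(benzyloxy)phenyl]-3-diazopropan-2-one, would lose nitrogen on irradiation or with AgO2CPh and Et3N. Wolff rearrangement moves the arylmethyl group to the carbene carbon, and 1-hexacosanol 2 traps the ketene to give hexacosyl 3-[4-(benzyloxy)phenyl]propanoate A5; hydrogenolysis then gives 9.
- Merits: the homologation logic is reliable. The wax alcohol enters only at the key step, so all earlier intermediates are small and easily purified. The final hydrogenolysis is neutral and at least as gentle toward the ester as buffered fluoride. In these two respects the road equals or surpasses the chosen plan.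
- Weak points: A4 requires a hazardous diazoalkane reagent. The ketene has to be captured by a sparingly soluble, high-molecular-weight alcohol. That alcohol cannot be used in excess without a difficult wax/wax separation, so ketene dimerisation and capture by adventitious water compete. Reaching an arylpropanoate by one-carbon homologation of an arylacetic acid is a detour when C3 and C4 building blocks exist.
- Comparison: the chosen plan avoids diazo compounds and uses 2 in a step where the other partner can be taken in excess.

**Alternative 3:** The cut lies inside the alkyl chain at C9=C10. Dec-9-en-1-yl 3-(4-hydroxyphenyl)propanoate A6 and excess octadec-1-ene A7 would undergo cross-metathesis with the second-generation Grubbs catalyst RuCl2(=CHPh)(PCy3)(H2IMes), losing ethylene. The product is (E)-hexacos-9-en-1-yl 3-(4-hydroxyphenyl)propanoate A8 together with its Z isomer, and hydrogenation of the mixture gives 9.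
- Merits: the C26 alcohol, the most expensive input of the chosen plan, is replaced by commodity olefins. The free phenol is tolerated, so no protecting group is needed. In raw-material cost and protecting-group economy this road is better.
- Weak points: both partners are unhindered terminal olefins of the same reactivity class, so the cross product forms statistically. The excess of A7 needed gives a long-chain hydrocarbon wax by self-metathesis, which must be separated from a wax ester. Ruthenium hydride species can shift the double bonds before metathesis; the resulting chain-length homologues become inseparable from 9 after hydrogenation. An extra reduction step is required.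
- Comparison: the chosen plan sets against the cost advantage the integrity of the chain length, which is bought as a single defined alcohol and never altered, and the absence of olefin chemistry.

Key step: step 4

Remark on the chemistry: the alkyl chain is taken as unbranched n-C26, and commercial 1-hexacosanol of single chain length is assumed, since its purity fixes the homogeneity of every later compound.

## Route

Step 1
Reactants: 1 succinic anhydride; 2 1-hexacosanol
Product: 3 4-(hexacosyloxy)-4-oxobutanoic acid
Conditions: 1 (1.5 equiv), DMAP (0.1 equiv), toluene/pyridine 4:1, 80 °C; dilute aq. HCl work-up
Reagents that add atoms: none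
Why: DMAP-catalysed ring opening of a cyclic anhydride by a primary alcohol (nucleophilic acyl substitution) stops at the half-ester because the carboxylate formed is no acylating agent; warm toluene keeps the waxy alcohol in solution and the excess anhydride is removed by aqueous washing.

Step 2
Reactants: 3 4-(hexacosyloxy)-4-oxobutanoic acid; 4 N-hydroxyphthalimide
Product: 5 1,3-dioxoisoindolin-2-yl hexacosyl butanedioate
Conditions: 4 (1.1 equiv), N,N'-diisopropylcarbodiimide (1.1 equiv), DMAP (0.1 equiv), CH2Cl2/THF, 25 °C
Reagents that add atoms: none
Why: Steglich-type carbodiimide condensation activates only the free carboxyl group as its O-acylisourea, which the acidic N-hydroxy compound intercepts; the hexacosyl ester at the other terminus is inert under these neutral conditions.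

Step 3
Reactants: 6 4-iodophenol
Product: 7 tert-butyl(4-iodophenoxy)dimethylsilane
Conditions: TBSCl (1.2 equiv), imidazole (2.0 equiv), DMF, 25 °C
Reagents that add atoms: tert-butyldimethylsilyl chloride (TBSCl), CC(C)(C)[Si](C)(C)Cl
Why: Standard O-silylation of a phenol through the N-silylimidazolium species; the aryl C–I bond is untouched and the product is a non-polar oil that is easily purified.

Step 4
Reactants: 5 1,3-dioxoisoindolin-2-yl hexacosyl butanedioate; 7 tert-butyl(4-iodophenoxy)dimethylsilane
Product: 8 hexacosyl 3-{4-[(tert-butyldimethylsilyl)oxy]phenyl}propanoate
Conditions: 7 (1.5 equiv), NiBr2(dme) (10 mol %), 4,4'-di-tert-butyl-2,2'-bipyridine (10 mol %), Zn powder (2 equiv), DMA/THF 1:1, 30 °C, argon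
Reagents that add atoms: none
Why: Nickel-catalysed reductive decarboxylative arylation of an N-hydroxyphthalimide ester with an aryl iodide (cross-electrophile coupling), a known reaction type for primary alkyl redox-active esters. Zinc reduces the bipyridine-ligated NiBr2 to zerovalent nickel, which undergoes oxidative addition into the C–I bond of 7 to give an aryl divalent nickel iodide. Single-electron transfer to 5 from a low-valent nickel species or from zinc breaks the N–O bond; loss of phthalimide anion and CO2 leaves the primary 2-(hexacosyloxycarbonyl)ethyl radical. The aryl nickel complex captures this radical to reach trivalent nickel, reductive elimination forms the C1'–C3 bond, and zinc returns the resulting monovalent nickel halide to the cycle. No ring closes and no stereocentre is formed. The selectivity required is cross-coupling over dimerisation of either partner; it rests on the two electrophiles being activated by different elementary steps (two-electron oxidative addition for the sp2 C–I bond, one-electron reduction for the phthalimide ester), so that the nickel centre carries one aryl group when it meets one alkyl radical. The iodine fixes the para position, the silyl ether keeps the phenol from being acylated by 5, and the THF co-solvent keeps the waxy ester dissolved so that radical generation does not outrun formation of the aryl nickel species.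

Step 5
Reactants: 8 hexacosyl 3-{4-[(tert-butyldimethylsilyl)oxy]phenyl}propanoate
Product: 9 hexacosyl 3-(4-hydroxyphenyl)propanoate
Conditions: tetrabutylammonium fluoride (1.1 equiv), AcOH (1.2 equiv), THF, 0 °C to 25 °C
Reagents that add atoms: none
Why: Fluoride-induced cleavage of an aryl silyl ether, driven by the strength of the Si–F bond; the acetic acid buffer protonates the phenoxide as it forms, so the primary alkyl ester should not undergo acyl transfer or hydrolysis.

## Compound list

1 | succinic anhydride (oxolane-2,5-dione) | O=C1CCC(=O)O1 | starting material
2 | 1-hexacosanol | CCCCCCCCCCCCCCCCCCCCCCCCCCO | starting material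
3 | 4-(hexacosyloxy)-4-oxobutanoic acid | CCCCCCCCCCCCCCCCCCCCCCCCCCOC(=O)CCC(=O)O | intermediate
4 | N-hydroxyphthalimide (2-hydroxyisoindoline-1,3-dione) | O=C1c2ccccc2C(=O)N1O | starting material
5 | 1,3-dioxoisoindolin-2-yl hexacosyl butanedioate | CCCCCCCCCCCCCCCCCCCCCCCCCCOC(=O)CCC(=O)ON1C(=O)c2ccccc2C1=O | intermediate
6 | 4-iodophenol | Oc1ccc(I)cc1 | starting material
7 | tert-butyl(4-iodophenoxy)dimethylsilane | CC(C)(C)[Si](C)(C)Oc1ccc(I)cc1 | intermediate
8 | hexacosyl 3-{4-[(tert-butyldimethylsilyl)oxy]phenyl}propanoate | CCCCCCCCCCCCCCCCCCCCCCCCCCOC(=O)CCc1ccc(O[Si](C)(C)C(C)(C)C)cc1 | intermediate
9 | hexacosyl 3-(4-hydroxyphenyl)propanoate (CNP0312891.0) | CCCCCCCCCCCCCCCCCCCCCCCCCCOC(=O)CCc1ccc(O)cc1 | target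

## Step count and risk assessment

Total step count: 5. Longest linear sequence: 4 steps (steps 1, 2, 4, 5); step 3 is a one-step side branch.

**Step 4 (key step).** Several processes could erode the cross-coupling:
- reductive homocoupling of the aryl iodide;
- premature reduction of the phthalimide ester before an aryl nickel species is present, leading to hydrogen-atom capture or dimerisation of the alkyl radical;
- β-hydride elimination from an alkyl nickel intermediate;
- slow reaction caused by incomplete dissolution of the C26 ester in the amide solvent.

By-products that carry the hexacosyl chain would also be difficult to separate from 8.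

The fallback keeps the C1'–C3 bond but forms it by a two-electron palladium pathway at the alkene oxidation level, setting out from 1-hexacosanol 2 and the aryl iodide 7. Acylation of 2 with acryloyl chloride (Et3N, CH2Cl2, 0 °C) would give hexacosyl prop-2-enoate F1. A Mizoroki–Heck reaction of F1 with 7 (Pd(OAc)2, P(o-tol)3, Et3N, MeCN/toluene, 85 °C) would give hexacosyl (2E)-3-{4-[(tert-butyldimethylsilyl)oxy]phenyl}prop-2-enoate F2. Hydrogenation of the alkene (H2, 10% Pd/C, EtOAc/THF, 25 °C) would return to the route at 8.

**Step 2.** Three things could go wrong: rearrangement of the O-acylisourea to an unreactive N-acylurea, hydrolysis of the activated ester during aqueous work-up or on silica, and co-precipitation of the urea with the waxy product.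

The fallback replaces carbodiimide activation by a discrete acyl chloride, setting out from the acid 3. Oxalyl chloride with catalytic DMF in CH2Cl2 would give hexacosyl 4-chloro-4-oxobutanoate F3. After evaporation, F3 would be added to N-hydroxyphthalimide 4 and Et3N in CH2Cl2 at 0 °C, returning to the route at 5; the product could then be purified by crystallisation and not by chromatography.

**Step 5.** Insufficient buffering could allow acyl transfer from the alkyl ester to the liberated phenoxide, or ester hydrolysis by the basic fluoride source. Desilylation could also be incomplete if the wax separates from cold THF.

The fallback changes the protecting-group strategy so that the last step is a neutral hydrogenolysis, setting out from 4-iodophenol 6 and the phthalimide ester 5. Alkylation of 6 with 4-methoxybenzyl chloride (K2CO3, DMF, 50 °C) would give 1-iodo-4-[(4-methoxyphenyl)methoxy]benzene F4. The same nickel-catalysed reductive coupling of F4 with 5 (NiBr2(dme), 4,4'-di-tert-butyl-2,2'-bipyridine, Zn powder, DMA/THF, 30 °C) would give hexacosyl 3-{4-[(4-methoxyphenyl)methoxy]phenyl}propanoate F5. Hydrogenolysis of the benzylic C–O bond (H2, 10% Pd/C, EtOAc/THF, 25 °C) would arrive at the target 9.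

## Further compounds

F1 | step 4 | hexacosyl prop-2-enoate | CCCCCCCCCCCCCCCCCCCCCCCCCCOC(=O)C=C
F2 | step 4 | hexacosyl (2E)-3-{4-[(tert-butyldimethylsilyl)oxy]phenyl}prop-2-enoate | CCCCCCCCCCCCCCCCCCCCCCCCCCOC(=O)/C=C/c1ccc(O[Si](C)(C)C(C)(C)C)cc1
F3 | step 2 | hexacosyl 4-chloro-4-oxobutanoate | CCCCCCCCCCCCCCCCCCCCCCCCCCOC(=O)CCC(Cl)=O
F4 | step 5 | 1-iodo-4-[(4-methoxyphenyl)methoxy]benzene | COc1ccc(COc2ccc(I)cc2)cc1
F5 | step 5 | hexacosyl 3-{4-[(4-methoxyphenyl)methoxy]phenyl}propanoate | CCCCCCCCCCCCCCCCCCCCCCCCCCOC(=O)CCc1ccc(OCc2ccc(OC)cc2)cc1
A1 | alternative 1 | hexacosyl 5-oxopentanoate | CCCCCCCCCCCCCCCCCCCCCCCCCCOC(=O)CCCC=O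
A2 | alternative 1 | but-3-en-2-one | CC(=O)C=C
A3 | alternative 1 | hexacosyl 3-(4-oxocyclohex-2-en-1-yl)propanoate (racemate) | CCCCCCCCCCCCCCCCCCCCCCCCCCOC(=O)CCC1CCC(=O)C=C1
A4 | alternative 2 | 1-[4-(benzyloxy)phenyl]-3-diazopropan-2-one | [N-]=[N+]=CC(=O)Cc1ccc(OCc2ccccc2)cc1
A5 | alternative 2 | hexacosyl 3-[4-(benzyloxy)phenyl]propanoate | CCCCCCCCCCCCCCCCCCCCCCCCCCOC(=O)CCc1ccc(OCc2ccccc2)cc1
A6 | alternative 3 | dec-9-en-1-yl 3-(4-hydroxyphenyl)propanoate | C=CCCCCCCCCOC(=O)CCc1ccc(O)cc1
A7 | alternative 3 | octadec-1-ene | CCCCCCCCCCCCCCCCC=C
A8 | alternative 3 | (E)-hexacos-9-en-1-yl 3-(4-hydroxyphenyl)propanoate | CCCCCCCCCCCCCCCC/C=C/CCCCCCCCOC(=O)CCc1ccc(O)cc1
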